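The route rests on reading ring A of the pyrano[3,4-c]pyran-3-one (C-4a, C-5, C-6, O-7, C-8, C-8a) as a [4+2] adduct: the heterodiene O-7=C-8–C-8a=C-4a joins the enol ether C-5=C-6, while an ester on C-8a activates the diene and later becomes C-1. In one flask a formylacetate and 3-silyloxypropanal condense to the 2-formylacrylate (C-4a=C-8a), which takes up an (E)-enynyl ethyl ether under Cu(OTf)2 and a tert-butyl bis(oxazoline) ligand; ring A and the stereocentres C-4a, C-5 and C-6 arise together from three small achiral pieces. Ring B then follows by lactone transposition, and the alkyne is turned into the C-5 alkenyl chain.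

Key step: step 5

Numbering used throughout, also for monocyclic intermediates: ring B C-1, O-2, C-3, C-4, C-4a, C-8a; ring A C-4a, C-5, C-6, O-7, C-8, C-8a.
Assumption 1: the enol ether is used as its ethyl ether, because the geometrically pure (E)-2-ethoxyethenylboronate is commercial; the alkoxy group is a spectator that leaves in step 8.
Assumption 2: the enantiomer of the ligand in step 5 is chosen so that 12 is formed; which antipode exposes the required face of the copper-bound formyl ester has to be established in the first run, and both are equally available.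

Step 1
Reactants: 1 methyl acetate; 2 methyl formate
Product: 3 sodium (E)-3-methoxy-3-oxoprop-1-en-1-olate (sodium enolate of methyl 3-oxopropanoate)
Conditions: NaH, MeOH (cat.), Et2O, 0 °C to rt; solid filtered off
Reagents that add atoms: sodium hydride, [Na+].[H-]
Why: Crossed Claisen condensation in which methyl formate cannot enolise and is the better electrophile, while the product precipitates as its stable sodium enolate and pulls the equilibrium over.

Step 2
Reactants: 4 3-(tert-butyldimethylsilyloxy)propan-1-ol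
Product: 5 3-(tert-butyldimethylsilyloxy)propanal
Conditions: TEMPO (10 mol %), PhI(OAc)2, CH2Cl2, rt
Reagents that add atoms: none
Why: Oxoammonium (TEMPO) oxidation of a primary alcohol stops at the aldehyde under anhydrous conditions and leaves the silyl ether alone; the aldehyde is used fresh.

Step 3
Reactants: 6 trimethylsilylacetylene
Product: 7 (bromoethynyl)trimethylsilane
Conditions: NBS (1.05 equiv), AgNO3 (10 mol %), acetone, rt
Reagents that add atoms: N-bromosuccinimide, O=C1CCC(=O)N1Br
Why: Silver-catalysed electrophilic bromination of a terminal alkyne through the silver acetylide is a standard route to 1-bromoalkynes, and with one equivalent of NBS the terminal C–H reacts far faster than the C–Si bond.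

Step 4
Reactants: 7 (bromoethynyl)trimethylsilane; 8 (E)-2-(2-ethoxyethenyl)-4,4,5,5-tetramethyl-1,3,2-dioxaborolane
Product: 9 (E)-1-ethoxy-4-(trimethylsilyl)but-1-en-3-yne
Conditions: Pd(PPh3)4 (3 mol %), K3PO4, THF/H2O (20:1), rt
Reagents that add atoms: none
Why: Suzuki–Miyaura coupling of an alkenylboronate with a 1-bromoalkyne proceeds with retention of the alkene geometry, so the E enol ether is fixed by the boronate.

Step 5
Reactants: 3 sodium enolate of methyl 3-oxopropanoate; 5 3-(tert-butyldimethylsilyloxy)propanal; 9 (E)-1-ethoxy-4-(trimethylsilyl)but-1-en-3-yne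
Product: 12 methyl (2S,3R,4S)-4-[2-(tert-butyldimethylsilyloxy)ethyl]-2-ethoxy-3-[(trimethylsilyl)ethynyl]-3,4-dihydro-2H-pyran-5-carboxylate, via methyl 3-oxopropanoate 10 (not isolated), via methyl (Z)-2-formyl-5-(tert-butyldimethylsilyloxy)pent-2-enoate 11 (not isolated)
Conditions: HCl (1.0 equiv, in Et2O), CH2Cl2, –20 °C; 5, piperidinium acetate (5 mol %), 4 Å MS, 0 °C; then 9, Cu(OTf)2 (12 mol %), t-Bu-box (13 mol %, the enantiomer that gives the 2S,3R,4S adduct), –78 to –40 °C
Reagents that add atoms: none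
Why: Knoevenagel condensation of the liberated formyl ester 10 with aldehyde 5 gives the 2-formylacrylate 11, in which the formyl C=O and the new C-4a=C-8a bond form an electron-poor 1-oxa-1,3-diene held on divalent copper through the formyl and ester oxygens. Enol ether 9 then adds in a concerted but asynchronous inverse-electron-demand hetero-Diels–Alder reaction, C-5 bonding to C-4a ahead of O-7 to C-6; the closest known reaction types are the domino Knoevenagel–hetero-Diels–Alder reaction of alkylidene 1,3-dicarbonyl compounds with enol ethers and the copper bis(oxazoline)-catalysed cycloaddition of chelating oxadienes. Ring A is closed by the [4+2] cycloaddition itself, both new bonds forming suprafacially on each partner. C-4a and C-6 should become cis through the endo position of the ethoxy group, C-5 trans to both because the E geometry of 9 is retained, and the absolute configuration should come from the C2-symmetric ligand, whose tert-butyl groups block one face of the planar chelate. The step needs regioselectivity, secured by the polarisation of both partners, the formyl and not the ester carbonyl as diene terminus, and a catalysed pathway that outruns the thermal one, secured by running the cycloaddition at –78 °C with the catalyst in excess over the ammonium salt. The E and Z isomers of 11 interconvert and only the one with the chain anti to the formyl group reacts readily, so the endo rule translates into the 4a,6-cis pattern.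

Step 6
Reactants: 12 methyl (2S,3R,4S)-4-[2-(tert-butyldimethylsilyloxy)ethyl]-2-ethoxy-3-[(trimethylsilyl)ethynyl]-3,4-dihydro-2H-pyran-5-carboxylate
Product: 13 (4aS,5R,6S)-6-ethoxy-5-ethynyl-4,4a,5,6-tetrahydro-1H,3H-pyrano[3,4-c]pyran-1-one
Conditions: TBAF (2.2 equiv), THF, 0 °C to rt
Reagents that add atoms: none
Why: Fluoride cleaves the C–Si bond of the alkyne and the O–Si bond, and the freed C-3 alkoxide closes a six-membered lactone on the C-8a ester (intramolecular transesterification), which protects the C-3 oxygen and turns C-1 into a lactone carbonyl that can be reduced cleanly to the aldehyde level.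

Step 7
Reactants: 13 (4aS,5R,6S)-6-ethoxy-5-ethynyl-4,4a,5,6-tetrahydro-1H,3H-pyrano[3,4-c]pyran-1-one
Product: 14 (4aS,5S,6S)-6-ethoxy-5-(1-iodoethenyl)-4,4a,5,6-tetrahydro-1H,3H-pyrano[3,4-c]pyran-1-one
Conditions: B-iodo-9-BBN, hexane/CH2Cl2, –20 to 0 °C; then AcOH, 0 °C
Reagents that add atoms: B-iodo-9-borabicyclo[3.3.1]nonane, IB1C2CCCC1CCC2
Why: cis-Iodoboration of the terminal alkyne puts boron on the terminal and iodine on the internal carbon, and protodeboronation with acetic acid leaves the 2-iodoalkene (net Markovnikov hydroiodination); the acetal is deactivated by the vinylogous carbonate ring oxygen, and the C-5 descriptor changes only because iodine changes the priorities.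

Step 8
Reactants: 14 (4aS,5S,6S)-6-ethoxy-5-(1-iodoethenyl)-4,4a,5,6-tetrahydro-1H,3H-pyrano[3,4-c]pyran-1-one
Product: 15 (4aS,5S)-6-hydroxy-5-(1-iodoethenyl)-4,4a,5,6-tetrahydro-1H,3H-pyrano[3,4-c]pyran-1-one (both C-6 epimers)
Conditions: 2 M HCl (aq.), THF, 40 °C
Reagents that add atoms: water, O
Why: Acid hydrolysis of the mixed acetal is placed here because O-7 is still part of a vinylogous carbonate, so the enol ether is not protonated and the lactol stays ring-closed as in conjugated iridoid aglycones; the trans arrangement at C-4a/C-5 is the relaxed one and is not endangered by ring–chain equilibration.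

Step 9
Reactants: 15 (4aS,5S)-6-hydroxy-5-(1-iodoethenyl)-4,4a,5,6-tetrahydro-1H,3H-pyrano[3,4-c]pyran-1-one
Product: 16 (4aS,5S,6R)-6-(tert-butyldimethylsilyloxy)-5-(1-iodoethenyl)-4,4a,5,6-tetrahydro-1H,3H-pyrano[3,4-c]pyran-1-one
Conditions: TBSCl, imidazole, DMF, 0 °C
Reagents that add atoms: tert-butyldimethylsilyl chloride, CC(C)(C)[Si](C)(C)Cl
Why: Kinetic O-silylation of the equilibrating lactol should take the less hindered equatorial hydroxyl trans to the C-5 substituent, which sets C-6 as in the target (the descriptor becomes R only through the silicon priority) and gives an acetal that survives the hydride, borane, ruthenium and palladium steps; a minor C-6 epimer would be removed by chromatography.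

Step 10
Reactants: 16 (4aS,5S,6R)-6-(tert-butyldimethylsilyloxy)-5-(1-iodoethenyl)-4,4a,5,6-tetrahydro-1H,3H-pyrano[3,4-c]pyran-1-one
Product: 17 (4aS,5S,6R)-6-(tert-butyldimethylsilyloxy)-5-(1-iodoethenyl)-4,4a,5,6-tetrahydro-1H,3H-pyrano[3,4-c]pyran-1-ol (C-1 epimers, in equilibrium with the ring-opened hydroxy aldehyde)
Conditions: i-Bu2AlH (1.2 equiv), CH2Cl2, –78 °C; aq. potassium sodium tartrate
Reagents that add atoms: none
Why: Partial reduction of a lactone to the lactol with diisobutylaluminium hydride at low temperature, where the aluminium hemiacetal persists until work-up; the aldehyde tautomer released afterwards is a vinylogous formate and is never exposed to the hydride.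

Step 11
Reactants: 17 (4aS,5S,6R)-6-(tert-butyldimethylsilyloxy)-5-(1-iodoethenyl)-4,4a,5,6-tetrahydro-1H,3H-pyrano[3,4-c]pyran-1-ol
Product: 18 (1S)-1-[(2R,3S,4S)-2-(tert-butyldimethylsilyloxy)-4-(2-hydroxyethyl)-3-(1-iodoethenyl)-3,4-dihydro-2H-pyran-5-yl]but-3-en-1-ol
Conditions: (–)-Ipc2B(allyl) (2.5 equiv), Et2O, –78 to –20 °C; then pH 7 buffer, MeOH, H2O2, 0 °C
Reagents that add atoms: (–)-B-allyldiisopinocampheylborane, C[C@H]1[C@H](B(CC=C)[C@@H]3C[C@@H]4C[C@H]([C@H]3C)C4(C)C)C[C@@H]2C[C@H]1C2(C)C
Why: Brown allylation of the open hydroxy aldehyde through a closed chair transition state; the reagent derived from (+)-α-pinene adds to the Si face of aldehydes, which should give (1S) under reagent control, and the neutral conditions spare the silyl acetal and the enol ether.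

Step 12
Reactants: 18 (1S)-1-[(2R,3S,4S)-2-(tert-butyldimethylsilyloxy)-4-(2-hydroxyethyl)-3-(1-iodoethenyl)-3,4-dihydro-2H-pyran-5-yl]but-3-en-1-ol; 19 methacrolein (2-methylprop-2-enal)
Product: 20 (2E,5S)-5-[(2R,3S,4S)-2-(tert-butyldimethylsilyloxy)-4-(2-hydroxyethyl)-3-(1-iodoethenyl)-3,4-dihydro-2H-pyran-5-yl]-5-hydroxy-2-methylpent-2-enal
Conditions: 19 (10 equiv), second-generation Hoveyda–Grubbs catalyst RuCl2(H2IMes)(=CH-C6H4-2-OiPr) (5 mol %), CH2Cl2, 40 °C
Reagents that add atoms: none
Why: Olefin cross-metathesis of the only monosubstituted alkene with an excess of the 2-substituted acrolein should give the E trisubstituted enal under thermodynamic control; the iodoalkene and the trisubstituted enol ether are too hindered to enter the cycle, and the step precedes completion of the C-5 chain so that no ring-closing metathesis onto a 1,1-dialkyl alkene can compete.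

Step 13
Reactants: 21 5-chloropentan-2-one
Product: 22 5-iodopentan-2-one
Conditions: NaI, acetone, reflux
Reagents that add atoms: sodium iodide, [Na+].[I-]
Why: Finkelstein halide exchange driven by precipitation of NaCl.

Step 14
Reactants: 20 (2E,5S)-5-[(2R,3S,4S)-2-(tert-butyldimethylsilyloxy)-4-(2-hydroxyethyl)-3-(1-iodoethenyl)-3,4-dihydro-2H-pyran-5-yl]-5-hydroxy-2-methylpent-2-enal; 22 5-iodopentan-2-one
Product: 24 (2E,5S)-5-[(2R,3R,4S)-2-(tert-butyldimethylsilyloxy)-4-(2-hydroxyethyl)-3-(6-oxohept-1-en-2-yl)-3,4-dihydro-2H-pyran-5-yl]-5-hydroxy-2-methylpent-2-enal, via (4-oxopentyl)zinc iodide 23 (not isolated)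
Conditions: 22, Zn dust, LiCl, THF, 40 °C; then 20, Pd(PPh3)4 (5 mol %), THF, rt (4 equiv of 23)
Reagents that add atoms: none
Why: Negishi coupling of the 2-iodoalkene with an alkylzinc iodide made by direct zinc insertion; alkylzinc halides tolerate the ketone, the enal and free hydroxyl groups (the excess covers slow protonolysis), the coupling precedes any allylic ester so that zerovalent palladium finds only the C–I bond, and the C-5 descriptor returns to R only because iodine is gone.

Step 15
Reactants: 24 (2E,5S)-5-[(2R,3R,4S)-2-(tert-butyldimethylsilyloxy)-4-(2-hydroxyethyl)-3-(6-oxohept-1-en-2-yl)-3,4-dihydro-2H-pyran-5-yl]-5-hydroxy-2-methylpent-2-enal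
Product: 25 (2E)-4-[(1S,4aS,5R,6R)-6-(tert-butyldimethylsilyloxy)-3-oxo-5-(6-oxohept-1-en-2-yl)-4,4a,5,6-tetrahydro-1H,3H-pyrano[3,4-c]pyran-1-yl]-2-methylbut-2-enal
Conditions: TEMPO (20 mol %), PhI(OAc)2 (2.5 equiv), CH2Cl2, rt
Reagents that add atoms: none
Why: Oxidative lactonisation of a 1,5-diol, in which the primary C-3 alcohol is oxidised first, the aldehyde is captured by the C-1 hydroxyl as a six-membered lactol and this is oxidised to the δ-lactone, which closes ring B without touching the C-1 stereocentre.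

Step 16
Reactants: 25 (2E)-4-[(1S,4aS,5R,6R)-6-(tert-butyldimethylsilyloxy)-3-oxo-5-(6-oxohept-1-en-2-yl)-4,4a,5,6-tetrahydro-1H,3H-pyrano[3,4-c]pyran-1-yl]-2-methylbut-2-enal
Product: 26 (1S,4aS,5R,6R)-6-(tert-butyldimethylsilyloxy)-1-[(2E)-4-hydroxy-3-methylbut-2-enyl]-5-(6-oxohept-1-en-2-yl)-4,4a,5,6-tetrahydro-1H,3H-pyrano[3,4-c]pyran-3-one
Conditions: NaBH4 (0.5 equiv), EtOH/CH2Cl2 (1:3), –78 °C
Reagents that add atoms: none
Why: Chemoselective borohydride 1,2-reduction, since at –78 °C in this solvent mixture an aldehyde, also a conjugated one, is reduced faster than a dialkyl ketone, while the lactone and the silyl acetal are inert.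

Step 17
Reactants: 26 (1S,4aS,5R,6R)-6-(tert-butyldimethylsilyloxy)-1-[(2E)-4-hydroxy-3-methylbut-2-enyl]-5-(6-oxohept-1-en-2-yl)-4,4a,5,6-tetrahydro-1H,3H-pyrano[3,4-c]pyran-3-one
Product: 28 (2E)-4-[(1S,4aS,5R,6R)-6-acetoxy-3-oxo-5-(6-oxohept-1-en-2-yl)-4,4a,5,6-tetrahydro-1H,3H-pyrano[3,4-c]pyran-1-yl]-2-methylbut-2-enyl acetate (CNP0120157.1), via 6-O-silyl monoacetate 27 (not isolated)
Conditions: Ac2O (4 equiv), Et3N, DMAP (cat.), CH2Cl2, 0 °C; then TBAF (1.2 equiv), THF, –40 to 0 °C
Reagents that add atoms: acetic anhydride, CC(=O)OC(C)=O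
Why: DMAP-catalysed acetylation of the primary alcohol is followed by fluoride-triggered desilylative acylation, in which the anomeric alkoxide set free at low temperature is acetylated by the anhydride already present with retention at C-6, so that neither acid nor a free lactol, which the unconjugated enol ether and the allylic lactone would not survive, is needed.

Compound list
1 | methyl acetate | CC(=O)OC | starting material
2 | methyl formate | COC=O | starting material
3 | sodium (E)-3-methoxy-3-oxoprop-1-en-1-olate (sodium enolate of methyl 3-oxopropanoate) | [Na+].[O-]/C=C/C(=O)OC | intermediate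
4 | 3-(tert-butyldimethylsilyloxy)propan-1-ol | OCCCO[Si](C)(C)C(C)(C)C | starting material
5 | 3-(tert-butyldimethylsilyloxy)propanal | O=CCCO[Si](C)(C)C(C)(C)C | intermediate
6 | trimethylsilylacetylene | C#C[Si](C)(C)C | starting material
7 | (bromoethynyl)trimethylsilane | BrC#C[Si](C)(C)C | intermediate
8 | (E)-2-(2-ethoxyethenyl)-4,4,5,5-tetramethyl-1,3,2-dioxaborolane | CCO/C=C/B1OC(C)(C)C(C)(C)O1 | starting material
9 | (E)-1-ethoxy-4-(trimethylsilyl)but-1-en-3-yne | CCO/C=C/C#C[Si](C)(C)C | intermediate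
10 | methyl 3-oxopropanoate (not isolated) | COC(=O)CC=O | intermediate
11 | methyl (Z)-2-formyl-5-(tert-butyldimethylsilyloxy)pent-2-enoate (not isolated; interconverts with the E isomer) | COC(=O)/C(C=O)=C\CCO[Si](C)(C)C(C)(C)C | intermediate
12 | methyl (2S,3R,4S)-4-[2-(tert-butyldimethylsilyloxy)ethyl]-2-ethoxy-3-[(trimethylsilyl)ethynyl]-3,4-dihydro-2H-pyran-5-carboxylate (2,4-cis, 3 trans to both) | C[Si](C)(C)C#C[C@@H]1[C@@H](OCC)OC=C(C(=O)OC)[C@H]1CCO[Si](C)(C)C(C)(C)C | intermediate
13 | (4aS,5R,6S)-6-ethoxy-5-ethynyl-4,4a,5,6-tetrahydro-1H,3H-pyrano[3,4-c]pyran-1-one | C#C[C@@H]1[C@@H](OCC)OC=C2C(=O)OCC[C@H]21 | intermediate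
14 | (4aS,5S,6S)-6-ethoxy-5-(1-iodoethenyl)-4,4a,5,6-tetrahydro-1H,3H-pyrano[3,4-c]pyran-1-one | C=C(I)[C@@H]1[C@@H](OCC)OC=C2C(=O)OCC[C@H]21 | intermediate
15 | (4aS,5S)-6-hydroxy-5-(1-iodoethenyl)-4,4a,5,6-tetrahydro-1H,3H-pyrano[3,4-c]pyran-1-one (both C-6 epimers) | C=C(I)[C@@H]1C(O)OC=C2C(=O)OCC[C@H]21 | intermediate
16 | (4aS,5S,6R)-6-(tert-butyldimethylsilyloxy)-5-(1-iodoethenyl)-4,4a,5,6-tetrahydro-1H,3H-pyrano[3,4-c]pyran-1-one | C=C(I)[C@@H]1[C@@H](O[Si](C)(C)C(C)(C)C)OC=C2C(=O)OCC[C@H]21 | intermediate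
17 | (4aS,5S,6R)-6-(tert-butyldimethylsilyloxy)-5-(1-iodoethenyl)-4,4a,5,6-tetrahydro-1H,3H-pyrano[3,4-c]pyran-1-ol (C-1 epimers) | C=C(I)[C@@H]1[C@@H](O[Si](C)(C)C(C)(C)C)OC=C2C(O)OCC[C@H]21 | intermediate
18 | (1S)-1-[(2R,3S,4S)-2-(tert-butyldimethylsilyloxy)-4-(2-hydroxyethyl)-3-(1-iodoethenyl)-3,4-dihydro-2H-pyran-5-yl]but-3-en-1-ol | C=C(I)[C@@H]1[C@@H](O[Si](C)(C)C(C)(C)C)OC=C([C@@H](O)CC=C)[C@H]1CCO | intermediate
19 | methacrolein (2-methylprop-2-enal) | CC(=C)C=O | starting material
20 | (2E,5S)-5-[(2R,3S,4S)-2-(tert-butyldimethylsilyloxy)-4-(2-hydroxyethyl)-3-(1-iodoethenyl)-3,4-dihydro-2H-pyran-5-yl]-5-hydroxy-2-methylpent-2-enal | C=C(I)[C@@H]1[C@@H](O[Si](C)(C)C(C)(C)C)OC=C([C@@H](O)C/C=C(\C)C=O)[C@H]1CCO | intermediate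
21 | 5-chloropentan-2-one | CC(=O)CCCCl | starting material
22 | 5-iodopentan-2-one | CC(=O)CCCI | intermediate
23 | (4-oxopentyl)zinc iodide (not isolated) | CC(=O)CCC[Zn]I | intermediate
24 | (2E,5S)-5-[(2R,3R,4S)-2-(tert-butyldimethylsilyloxy)-4-(2-hydroxyethyl)-3-(6-oxohept-1-en-2-yl)-3,4-dihydro-2H-pyran-5-yl]-5-hydroxy-2-methylpent-2-enal | C=C(CCCC(C)=O)[C@@H]1[C@@H](O[Si](C)(C)C(C)(C)C)OC=C([C@@H](O)C/C=C(\C)C=O)[C@H]1CCO | intermediate
25 | (2E)-4-[(1S,4aS,5R,6R)-6-(tert-butyldimethylsilyloxy)-3-oxo-5-(6-oxohept-1-en-2-yl)-4,4a,5,6-tetrahydro-1H,3H-pyrano[3,4-c]pyran-1-yl]-2-methylbut-2-enal | C=C(CCCC(C)=O)[C@@H]1[C@@H](O[Si](C)(C)C(C)(C)C)OC=C2[C@H](C/C=C(\C)C=O)OC(=O)C[C@H]21 | intermediate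
26 | (1S,4aS,5R,6R)-6-(tert-butyldimethylsilyloxy)-1-[(2E)-4-hydroxy-3-methylbut-2-enyl]-5-(6-oxohept-1-en-2-yl)-4,4a,5,6-tetrahydro-1H,3H-pyrano[3,4-c]pyran-3-one | C=C(CCCC(C)=O)[C@@H]1[C@@H](O[Si](C)(C)C(C)(C)C)OC=C2[C@H](C/C=C(\C)CO)OC(=O)C[C@H]21 | intermediate
27 | (2E)-4-[(1S,4aS,5R,6R)-6-(tert-butyldimethylsilyloxy)-3-oxo-5-(6-oxohept-1-en-2-yl)-4,4a,5,6-tetrahydro-1H,3H-pyrano[3,4-c]pyran-1-yl]-2-methylbut-2-enyl acetate (not isolated) | C=C(CCCC(C)=O)[C@@H]1[C@@H](O[Si](C)(C)C(C)(C)C)OC=C2[C@H](C/C=C(\C)COC(C)=O)OC(=O)C[C@H]21 | intermediate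
28 | (2E)-4-[(1S,4aS,5R,6R)-6-acetoxy-3-oxo-5-(6-oxohept-1-en-2-yl)-4,4a,5,6-tetrahydro-1H,3H-pyrano[3,4-c]pyran-1-yl]-2-methylbut-2-enyl acetate (CNP0120157.1) | C=C(CCCC(C)=O)[C@@H]1[C@@H](OC(C)=O)OC=C2[C@H](C/C=C(\C)COC(C)=O)OC(=O)C[C@H]21 | target

Total step count: 17 steps.
Longest linear sequence: 14 steps (from 6 through steps 3 to 12 and 14 to 17).

Steps most likely to fail

1. Step 5. Risk: insufficient facial discrimination on the copper chelate, or an uncatalysed cycloaddition that competes and erodes both the enantiomeric purity and the endo preference. Fallback: 3 is neutralised with HCl in Et2O as in step 5, and the three components 3, 5 and 9 are combined without copper under ethylenediammonium diacetate catalysis (CH2Cl2, 4 Å MS, rt), the classical domino Knoevenagel–hetero-Diels–Alder conditions. This should give 12 as a racemate, that is together with its mirror image methyl (2R,3S,4R)-4-[2-(tert-butyldimethylsilyloxy)ethyl]-2-ethoxy-3-[(trimethylsilyl)ethynyl]-3,4-dihydro-2H-pyran-5-carboxylate F1 in equal amount. Treatment of the mixture of 12 and F1 with TBAF as in step 6 should give 13 and its enantiomer (4aR,5S,6R)-6-ethoxy-5-ethynyl-4,4a,5,6-tetrahydro-1H,3H-pyrano[3,4-c]pyran-1-one F2 side by side, and F2 is removed by preparative chromatography on a chiral stationary phase. The fallback sets out from 3, 5 and 9 and comes back to the route at 13.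

2. Step 12. Risk: stalling of the metathesis through deactivation of the ruthenium carbene (chelation by the diol and the enol ether oxygen, or interference of the iodoalkene), with alkene isomerisation as a side path. Fallback: the five-carbon chain is added in one piece by a vinylogous aldol reaction, setting out from lactol 17. Silylation with TESCl and imidazole in CH2Cl2 traps the open form as (2R,3S,4S)-2-(tert-butyldimethylsilyloxy)-3-(1-iodoethenyl)-4-[2-(triethylsilyloxy)ethyl]-3,4-dihydro-2H-pyran-5-carbaldehyde F3 in one operation. A vinylogous Mukaiyama aldol reaction of F3 with tert-butyl(dimethyl)[(2-methylbuta-1,3-dien-1-yl)oxy]silane, promoted by an N-tosyltryptophan-derived B-phenyl oxazaborolidinone in EtCN at –78 °C (the enantiomer of the promoter being chosen for attack on the Si face of the aldehyde), should bond the γ-carbon to C-1 and give after aqueous work-up (2E,5S)-5-[(2R,3S,4S)-2-(tert-butyldimethylsilyloxy)-3-(1-iodoethenyl)-4-[2-(triethylsilyloxy)ethyl]-3,4-dihydro-2H-pyran-5-yl]-5-hydroxy-2-methylpent-2-enal F4 as the E enal. Pyridine-buffered HF·pyridine at 0 °C then removes only the primary triethylsilyl group of F4 and the route is rejoined at 20.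

3. Step 17. Risk: ring opening of the anomeric alkoxide before it is acylated, or anomerisation that delivers the wrong configuration at C-6. Fallback: deprotection and acylation are separated and no free alkoxide is generated, setting out from 26. Acetylation (Ac2O, pyridine, 0 °C) gives 27, which is now isolated. Cleavage of the silyl acetal with pyridine-buffered HF·pyridine in THF at –20 °C should give the lactol (2E)-4-[(1S,4aS,5R)-6-hydroxy-3-oxo-5-(6-oxohept-1-en-2-yl)-4,4a,5,6-tetrahydro-1H,3H-pyrano[3,4-c]pyran-1-yl]-2-methylbut-2-enyl acetate F5 as a pair of equilibrating C-6 epimers. The lactol F5 is acetylated at once with Ac2O in pyridine at 0 °C, where the equatorial hydroxyl trans to the C-5 substituent should react faster, and the fallback ends at the target 28.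

Further compounds
F1 | step 5 | methyl (2R,3S,4R)-4-[2-(tert-butyldimethylsilyloxy)ethyl]-2-ethoxy-3-[(trimethylsilyl)ethynyl]-3,4-dihydro-2H-pyran-5-carboxylate | C[Si](C)(C)C#C[C@H]1[C@H](OCC)OC=C(C(=O)OC)[C@@H]1CCO[Si](C)(C)C(C)(C)C
F2 | step 5 | (4aR,5S,6R)-6-ethoxy-5-ethynyl-4,4a,5,6-tetrahydro-1H,3H-pyrano[3,4-c]pyran-1-one | C#C[C@H]1[C@H](OCC)OC=C2C(=O)OCC[C@@H]21
F3 | step 12 | (2R,3S,4S)-2-(tert-butyldimethylsilyloxy)-3-(1-iodoethenyl)-4-[2-(triethylsilyloxy)ethyl]-3,4-dihydro-2H-pyran-5-carbaldehyde | C=C(I)[C@@H]1[C@@H](O[Si](C)(C)C(C)(C)C)OC=C(C=O)[C@H]1CCO[Si](CC)(CC)CC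
F4 | step 12 | (2E,5S)-5-[(2R,3S,4S)-2-(tert-butyldimethylsilyloxy)-3-(1-iodoethenyl)-4-[2-(triethylsilyloxy)ethyl]-3,4-dihydro-2H-pyran-5-yl]-5-hydroxy-2-methylpent-2-enal | C=C(I)[C@@H]1[C@@H](O[Si](C)(C)C(C)(C)C)OC=C([C@@H](O)C/C=C(\C)C=O)[C@H]1CCO[Si](CC)(CC)CC
F5 | step 17 | (2E)-4-[(1S,4aS,5R)-6-hydroxy-3-oxo-5-(6-oxohept-1-en-2-yl)-4,4a,5,6-tetrahydro-1H,3H-pyrano[3,4-c]pyran-1-yl]-2-methylbut-2-enyl acetate | C=C(CCCC(C)=O)[C@@H]1C(O)OC=C2[C@H](C/C=C(\C)COC(C)=O)OC(=O)C[C@H]21
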